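The benzene ring of the indane is taken apart into two three-carbon pieces. C4–C5–C6, with the oxygenated one-carbon substituents on C4 and C6, is dimethyl 3-oxopentanedioate. C7, C7a and C3a are the formyl carbon, α-carbon and carbonyl carbon of 2-(hydroxymethylene)-4,4-dimethylcyclopentanone, whose ring becomes the gem-dimethylcyclopentane. One base-mediated operation forms C6–C7 and C3a–C4 and aromatises, giving a C5 phenol flanked by two esters. The phenol is exchanged (triflate, then vinyl) for a masked chloroethyl chain, the esters are told apart by their ortho neighbours (C7–H against the C3 methylene), and the chain is unveiled last so that no hydroxyethyl group meets a ring ester.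

Key step: step 2

Remark: the target has no stereocenter; all bicyclic intermediates keep the indane locants of the target (C4 acetoxymethyl side, C5 chain, C6 butanoyloxymethyl side), and formylation of 1 is assumed to occur at the methylene remote from the gem-dimethyl group.

Step 1
Reactants: 1 3,3-dimethylcyclopentan-1-one; 2 ethyl formate
Product: 3 (Z)-2-(hydroxymethylene)-4,4-dimethylcyclopentan-1-one
Conditions: NaOMe (1.2 equiv), HCO2Et (1.5 equiv), Et2O, 0 °C → rt; then cold 1 M HCl
Reagents that add atoms: none
Why: Crossed Claisen condensation (α-formylation) under reversible alkoxide conditions should acylate the unhindered C5 methylene of 1 in preference to the neopentyl-type C2 methylene and is driven by formation of the stabilised sodium enolate, which on acidification should give the hydrogen-bonded Z-enol.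

Step 2
Reactants: 3 (Z)-2-(hydroxymethylene)-4,4-dimethylcyclopentan-1-one; 4 dimethyl 3-oxopentanedioate
Product: 6 dimethyl 5-hydroxy-2,2-dimethylindane-4,6-dicarboxylate, via Knoevenagel adduct 5 (not isolated)
Conditions: NaOMe (2.2 equiv), MeOH, 0 °C → rt, then 60 °C; aq. HCl to pH 3
Reagents that add atoms: none
Why: The enolate of 4 should add to the formyl carbon of 3 (present in equilibrium with its keto aldehyde tautomer) and lose water in a Knoevenagel condensation, forming C6–C7 in adduct 5. The second active methylene should then attack the ring ketone in a 6-(enolexo)-exo-trig aldol closure that forms C3a–C4, after which loss of water and enolisation of the central ketone should deliver the benzene ring as the C5 phenol. The closest known reaction type is the alkoxide-mediated condensation of 2-hydroxymethylene ketones with dialkyl 3-oxoglutarates to give 2-hydroxyisophthalates. No stereocenter is created. The selectivity needed is carbon over oxygen cyclisation (pyranone formation), which the reversible alkoxide conditions and the aromatic sink should secure; regiochemistry is not an issue because 4 is twofold symmetric, so either order of bond formation gives the same arene. Methoxide is matched to the methyl esters so that no ester exchange can occur.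

Step 3
Reactants: 6 dimethyl 5-hydroxy-2,2-dimethylindane-4,6-dicarboxylate
Product: 7 dimethyl 2,2-dimethyl-5-(trifluoromethanesulfonyloxy)indane-4,6-dicarboxylate
Conditions: Tf2O (1.2 equiv), pyridine (3 equiv), CH2Cl2, 0 °C → rt
Reagents that add atoms: trifluoromethanesulfonic anhydride, FC(F)(F)S(=O)(=O)OS(=O)(=O)C(F)(F)F
Why: O-sulfonylation of the acidic, ester-flanked phenol with Tf2O and pyridine is standard for salicylate-type phenols and should give the aryl triflate without touching the esters.

Step 4
Reactants: 7 dimethyl 2,2-dimethyl-5-(trifluoromethanesulfonyloxy)indane-4,6-dicarboxylate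
Product: 8 dimethyl 5-ethenyl-2,2-dimethylindane-4,6-dicarboxylate
Conditions: Bu3SnCH=CH2 (1.3 equiv), Pd(PPh3)4 (5 mol%), LiCl (3 equiv), 1,4-dioxane, 100 °C
Reagents that add atoms: tributyl(vinyl)stannane, C=C[Sn](CCCC)(CCCC)CCCC
Why: Stille cross-coupling should succeed because the two ortho esters speed oxidative addition of zerovalent palladium into the aryl C–O bond, LiCl exchanges triflate for chloride on palladium, the small vinyl group transmetalates at the flanked centre, and the neutral conditions spare the esters.

Step 5
Reactants: 8 dimethyl 5-ethenyl-2,2-dimethylindane-4,6-dicarboxylate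
Product: 9 5-ethenyl-4-(methoxycarbonyl)-2,2-dimethylindane-6-carboxylic acid
Conditions: LiOH·H2O (1.2 equiv), THF/MeOH/H2O, rt; then 1 M HCl
Reagents that add atoms: lithium hydroxide, [Li+].[OH-]
Why: Sterically controlled saponification (acyl–oxygen cleavage) should take only the C6 ester, which has C7–H on one side, while the C4 ester is wedged between the vinyl group and the C3 methylene and should resist a limiting amount of hydroxide at room temperature.

Step 6
Reactants: 9 5-ethenyl-4-(methoxycarbonyl)-2,2-dimethylindane-6-carboxylic acid
Product: 11 methyl 5-ethenyl-6-(hydroxymethyl)-2,2-dimethylindane-4-carboxylate, via isobutyl carbonic mixed anhydride 10 (not isolated)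
Conditions: i-BuOCOCl, N-methylmorpholine, THF, −15 °C; then NaBH4, H2O, 0 °C
Reagents that add atoms: none
Why: Reduction of a carboxylic acid through its mixed carbonic anhydride with NaBH4 should give the benzylic alcohol while leaving the hindered methyl ester and the vinyl group alone, which a borane reduction would not do because it hydroborates styrenes.

Step 7
Reactants: 11 methyl 5-ethenyl-6-(hydroxymethyl)-2,2-dimethylindane-4-carboxylate
Product: 12 methyl 6-(chloromethyl)-5-ethenyl-2,2-dimethylindane-4-carboxylate
Conditions: PPh3, N-chlorosuccinimide, CH2Cl2, 0 °C → rt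
Reagents that add atoms: N-chlorosuccinimide, ClN1C(=O)CCC1=O
Why: Appel-type chlorination by SN2 displacement of the alkoxyphosphonium should convert the primary benzylic alcohol cleanly, and the resulting chloride serves as a hydride-tolerant placeholder for the later butanoate so that no protecting group is needed at C6.

Step 8
Reactants: 12 methyl 6-(chloromethyl)-5-ethenyl-2,2-dimethylindane-4-carboxylate
Product: 13 [6-(chloromethyl)-5-ethenyl-2,2-dimethylindan-4-yl]methanol
Conditions: i-Bu2AlH (2.5 equiv), CH2Cl2, −78 → 0 °C; aq. potassium sodium tartrate (KNaC4H4O6)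
Reagents that add atoms: none
Why: Ester reduction with i-Bu2AlH should take the hindered C4 ester to the primary alcohol, and this hydride is known to leave benzylic halides and styrenes untouched at low temperature, as in reductions of (halomethyl)benzoates.

Step 9
Reactants: 13 [6-(chloromethyl)-5-ethenyl-2,2-dimethylindan-4-yl]methanol
Product: 14 [6-(chloromethyl)-5-ethenyl-2,2-dimethylindan-4-yl]methyl acetate
Conditions: Ac2O (1.5 equiv), pyridine, DMAP (2 mol%), CH2Cl2, 0 °C
Reagents that add atoms: acetic anhydride, CC(=O)OC(C)=O
Why: Nucleophile-catalysed O-acylation of the primary alcohol should be fast at 0 °C, and the low temperature and short contact should keep N-alkylation of the amines by the benzylic chloride negligible.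

Step 10
Reactants: 14 [6-(chloromethyl)-5-ethenyl-2,2-dimethylindan-4-yl]methyl acetate
Product: 15 [4-(acetoxymethyl)-5-ethenyl-2,2-dimethylindan-6-yl]methyl butanoate
Conditions: sodium butanoate (2 equiv), n-Bu4NI (10 mol%), DMF, 50 °C
Reagents that add atoms: sodium butanoate, CCCC(=O)[O-].[Na+]
Why: SN2 O-alkylation of a carboxylate by a benzylic chloride, assisted by in-situ Finkelstein exchange with iodide, should install the butanoate at C6 while the C4 acetate and the vinyl group are inert to the weakly basic carboxylate.

Step 11
Reactants: 15 [4-(acetoxymethyl)-5-ethenyl-2,2-dimethylindan-6-yl]methyl butanoate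
Product: 17 [4-(acetoxymethyl)-5-(2-hydroxyethyl)-2,2-dimethylindan-6-yl]methyl butanoate, via B-alkyl-9-borabicyclononane adduct 16 (not isolated)
Conditions: 9-BBN (1.5 equiv), THF, 0 → 40 °C; then 30% H2O2, aq. NaOAc, 0 °C → rt
Reagents that add atoms: hydrogen peroxide, OO
Why: Anti-Markovnikov hydroboration–oxidation with the bulky, ester-tolerant 9-BBN should place boron on the terminal carbon, the acetate-buffered peroxide oxidation should spare both esters, and because the ring carboxylates are already reduced the new alcohol cannot lactonise.

Step 12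
Reactants: 17 [4-(acetoxymethyl)-5-(2-hydroxyethyl)-2,2-dimethylindan-6-yl]methyl butanoate
Product: 18 [4-(acetoxymethyl)-5-(2-chloroethyl)-2,2-dimethylindan-6-yl]methyl butanoate
Conditions: PPh3, N-chlorosuccinimide, CH2Cl2, 0 °C → rt
Reagents that add atoms: N-chlorosuccinimide, ClN1C(=O)CCC1=O
Why: Appel-type chlorination by SN2 displacement at the primary carbon under neutral conditions should give the 2-chloroethyl chain without disturbing either ester.

Compound list
1 | 3,3-dimethylcyclopentan-1-one | O=C1CCC(C)(C)C1 | starting material
2 | ethyl formate | CCOC=O | starting material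
3 | (Z)-2-(hydroxymethylene)-4,4-dimethylcyclopentan-1-one | O=C1CC(C)(C)C/C1=C/O | intermediate
4 | dimethyl 3-oxopentanedioate | COC(=O)CC(=O)CC(=O)OC | starting material
5 | dimethyl 2-[(Z)-(4,4-dimethyl-2-oxocyclopentylidene)methyl]-3-oxopentanedioate (Knoevenagel adduct; the enolisable CH is not a fixed stereocenter) | O=C1CC(C)(C)C/C1=C/C(C(=O)OC)C(=O)CC(=O)OC | intermediate (not isolated)
6 | dimethyl 5-hydroxy-2,2-dimethylindane-4,6-dicarboxylate | COC(=O)c1cc2CC(C)(C)Cc2c(C(=O)OC)c1O | intermediate
7 | dimethyl 2,2-dimethyl-5-(trifluoromethanesulfonyloxy)indane-4,6-dicarboxylate | COC(=O)c1cc2CC(C)(C)Cc2c(C(=O)OC)c1OS(=O)(=O)C(F)(F)F | intermediate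
8 | dimethyl 5-ethenyl-2,2-dimethylindane-4,6-dicarboxylate | COC(=O)c1cc2CC(C)(C)Cc2c(C(=O)OC)c1C=C | intermediate
9 | 5-ethenyl-4-(methoxycarbonyl)-2,2-dimethylindane-6-carboxylic acid | OC(=O)c1cc2CC(C)(C)Cc2c(C(=O)OC)c1C=C | intermediate
10 | isobutyl carbonic mixed anhydride of acid 9 | CC(C)COC(=O)OC(=O)c1cc2CC(C)(C)Cc2c(C(=O)OC)c1C=C | intermediate (not isolated)
11 | methyl 5-ethenyl-6-(hydroxymethyl)-2,2-dimethylindane-4-carboxylate | OCc1cc2CC(C)(C)Cc2c(C(=O)OC)c1C=C | intermediate
12 | methyl 6-(chloromethyl)-5-ethenyl-2,2-dimethylindane-4-carboxylate | ClCc1cc2CC(C)(C)Cc2c(C(=O)OC)c1C=C | intermediate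
13 | [6-(chloromethyl)-5-ethenyl-2,2-dimethylindan-4-yl]methanol | ClCc1cc2CC(C)(C)Cc2c(CO)c1C=C | intermediate
14 | [6-(chloromethyl)-5-ethenyl-2,2-dimethylindan-4-yl]methyl acetate | ClCc1cc2CC(C)(C)Cc2c(COC(C)=O)c1C=C | intermediate
15 | [4-(acetoxymethyl)-5-ethenyl-2,2-dimethylindan-6-yl]methyl butanoate | CCCC(=O)OCc1cc2CC(C)(C)Cc2c(COC(C)=O)c1C=C | intermediate
16 | [4-(acetoxymethyl)-5-[2-(9-borabicyclo[3.3.1]nonan-9-yl)ethyl]-2,2-dimethylindan-6-yl]methyl butanoate | CCCC(=O)OCc1cc2CC(C)(C)Cc2c(COC(C)=O)c1CCB1C2CCCC1CCC2 | intermediate (not isolated)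
17 | [4-(acetoxymethyl)-5-(2-hydroxyethyl)-2,2-dimethylindan-6-yl]methyl butanoate | CCCC(=O)OCc1cc2CC(C)(C)Cc2c(COC(C)=O)c1CCO | intermediate
18 | [4-(acetoxymethyl)-5-(2-chloroethyl)-2,2-dimethylindan-6-yl]methyl butanoate | CCCC(=O)OCc1cc2c(c(COC(C)=O)c1CCCl)CC(C)(C)C2 | target

Total step count: 12. Longest linear sequence: 12 steps, from 1 to 18.

Steps most likely to fail

Step 2. The annulation may be starved by retro-Claisen loss of the formyl group from 3, by self-condensation of 4 under alkoxide, or by diversion into oxygen cyclisation. The fallback sets out from 3, which is condensed with dimethylamine (Me2NH in THF, molecular sieves, rt) to the vinylogous amide (E)-2-[(dimethylamino)methylidene]-4,4-dimethylcyclopentan-1-one F1, an electrophile that cannot deformylate. Heating F1 with 4 in AcOH should exchange the amine for the carbon nucleophile by addition–elimination, arriving at adduct 5. Subsequent treatment with NaOMe in MeOH should close and aromatise the ring, so the route is rejoined at 6.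

Step 5. The two esters may not differ enough in rate, because the C3 methylene is tied back in the five-membered ring and shields the C4 ester less than a free ortho alkyl group would; over-hydrolysis or a mixture of mono-acids would follow. The fallback sets out from 8 and moves the discrimination to the alcohol stage. Reduction of both esters with i-Bu2AlH (CH2Cl2, −78 → 0 °C) should give the diol (5-ethenyl-2,2-dimethylindane-4,6-diyl)dimethanol F2. Acylation with one equivalent of butanoyl chloride and 2,4,6-collidine at −78 °C should favour the less flanked C6 hydroxymethyl group and give [5-ethenyl-4-(hydroxymethyl)-2,2-dimethylindan-6-yl]methyl butanoate F3. Acetylation (Ac2O, pyridine, DMAP) then rejoins the route at 15.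

Step 11. Hydroboration may be sluggish at the twisted, doubly flanked vinyl group, and forcing it risks ester reduction, while the oxidative work-up risks acyl loss. The fallback sets out from 15. Epoxidation (mCPBA, NaHCO3, CH2Cl2) should give the racemic oxirane [4-(acetoxymethyl)-2,2-dimethyl-5-(oxiran-2-yl)indan-6-yl]methyl butanoate F4. Meinwald rearrangement (BF3·OEt2, CH2Cl2, −20 °C), with hydride shift to the benzylic carbon, should give the arylacetaldehyde [4-(acetoxymethyl)-2,2-dimethyl-5-(2-oxoethyl)indan-6-yl]methyl butanoate F5. Brief reduction with NaBH4 in MeOH at 0 °C should reduce only the aldehyde and rejoin the route at 17.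

Further compounds
F1 | step 2 | (E)-2-[(dimethylamino)methylidene]-4,4-dimethylcyclopentan-1-one | O=C1CC(C)(C)C/C1=C\N(C)C
F2 | step 5 | (5-ethenyl-2,2-dimethylindane-4,6-diyl)dimethanol | OCc1cc2CC(C)(C)Cc2c(CO)c1C=C
F3 | step 5 | [5-ethenyl-4-(hydroxymethyl)-2,2-dimethylindan-6-yl]methyl butanoate | CCCC(=O)OCc1cc2CC(C)(C)Cc2c(CO)c1C=C
F4 | step 11 | [4-(acetoxymethyl)-2,2-dimethyl-5-(oxiran-2-yl)indan-6-yl]methyl butanoate (racemic) | CCCC(=O)OCc1cc2CC(C)(C)Cc2c(COC(C)=O)c1C1CO1
F5 | step 11 | [4-(acetoxymethyl)-2,2-dimethyl-5-(2-oxoethyl)indan-6-yl]methyl butanoate | CCCC(=O)OCc1cc2CC(C)(C)Cc2c(COC(C)=O)c1CC=O
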